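(The numbers in the tables stem from a simulated flask for an exercise; noise was put on by code.)

**The gap.** Time is the first gap: the readings end at 4.00 h, and the new flasks stop at 5.0 h, at other loadings of initiator.

| flask | starting material | partner | initiator | remark | time |
|---|---|---|---|---|---|
| winter | 38 mM | 1 equiv | 0.66 mol% | run made earlier |  |
| midnight | 38 mM | 1 equiv | 1.6 mol% | run made earlier |  |
| autumn | 38 mM | 1 equiv | 4.4 mol% | run made earlier |  |
| oak | 38 mM | 1.00 equiv | 0.6 mol% |  | 5.0 h |
| larch | 38 mM | 1.00 equiv | 1 mol% |  | 5.0 h |
| alder | 38 mM | 1.00 equiv | 2 mol% |  | 5.0 h |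
| ash | 38 mM | 1.00 equiv | 4 mol% |  | 5.0 h |
| cedar | 38 mM | 1.00 equiv | 3 mol% |  | 5.0 h |

| run | time / h | target / % |
|---|---|---|
| winter | 0.333 | 18.4 |
| winter | 0.833 | 31.1 |
| winter | 1.50 | 39.2 |
| winter | 2.50 | 47.7 |
| winter | 4.00 | 57.6 |
| midnight | 0.333 | 25.8 |
| midnight | 0.833 | 43.6 |
| midnight | 1.50 | 52.2 |
| midnight | 2.50 | 61.4 |
| midnight | 4.00 | 68.3 |
| autumn | 0.250 | 31.8 |
| autumn | 0.500 | 47.1 |
| autumn | 1.00 | 62.0 |
| autumn | 2.00 | 72.2 |
| autumn | 4.00 | 82.5 |

(readings scatter by 1 percentage point)

1. all flasks from highest to lowest amount of target, in percent of the starting material charged, at 5.0 h (oak / larch / alder / ash / cedar)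
2. the amount of target, in percent of the starting material charged of the flask you put first, at 5.0 h
3. the amount of target, in percent of the starting material charged of the flask you put last, at 5.0 h



**Loading exponent.** With partner at 1.00 equiv, I follow the odds, the fraction of the charge that is target over the fraction that is not. At 4.00 h they read 1.36 in winter and 4.71 in autumn. The loading exponent (apparent order in initiator), the slope of ln odds against ln loading at a fixed time, reads 0.656. I move autumn to ash and winter to oak with it.

**Two extremes.** In the frozen version the odds stop at the last reading: ash 4.43, which is 81.6% target, and oak 1.28, which is 56.1%. In the steady version the odds grow in proportion to time: ash 84.7%, oak 61.5%.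

I expect ash and oak between the two, because autumn's odds read a growth factor of 1.82 from 2.00 h to 4.00 h, less than the steady factor of 2.00 yet above the frozen factor, though a scatter of 1 percentage point per reading blurs the gap to the steady factor. That reading gives a time exponent of 0.860, so I commit to 84.3% for ash and 60.8% for oak. The exponent is positive, so I rank the flasks by loading.

**The forecast.** It gives ash > cedar > alder > larch > oak, 84% and 61%, on the ground that "Yield rises monotonically across the tested range".

**The result.** The flasks give ash > cedar > alder > larch > oak, with ash at 83.9% and oak at 59.7%.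

    initiator → 2 initiating radical (k = 0.0570 h⁻¹)
    starting material + initiating radical → capped initiator + first chain carrier (k = 6.60 × 10⁵ M⁻¹ s⁻¹)
    partner + first chain carrier → target + second chain carrier (k = 2.90 × 10⁷ M⁻¹ h⁻¹)
    starting material + second chain carrier → released group + first chain carrier (k = 27000 M⁻¹ s⁻¹)
    2 second chain carrier → ended chains (k = 9.00 × 10⁷ M⁻¹ s⁻¹)
    starting material ⇌ dormant form (K = 2.80, k = 0.930 h⁻¹)
    2 starting material → self-condensation product (k = 0.0160 M⁻¹ h⁻¹)

**Parked charge.** Oak at 5.00 h holds 32.4% as dormant form, beside 7.9% free starting material. Carrying oak's odds of 1.48 to the loading of ash with the exponent 0.656 gives 83.7% target, and ash stands at 83.9%. Carrying them down to the neighbour of oak charged with 0.15 mol% initiator gives 37.4%, and that neighbour holds 39.3%.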